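(All runs come from a simulation from invented constants, noise included.)

The substrate of this flask is charged between the charges of two earlier runs, under a held gas phase of which none is in solution at the start.

| setting | north-east | west | flask |
|---|---|---|---|
| substrate | 0.17 M | 0.70 M | 0.35 M |
| gas phase | 150 mM (held) | 150 mM (held) | 150 mM (held) |
| remark | run made earlier | run made earlier |  |
| time |  |  | 1.5 h |

| run | time / min | target / % | substrate / % |
|---|---|---|---|
| north-east | 12.0 | 0 | 87 |
| north-east | 30.0 | 5 | 69 |
| north-east | 60.0 | 16 | 46 |
| north-east | 90.0 | 15 | 32 |
| west | 8.00 | 0 | 92 |
| west | 15.0 | 0 | 82 |
| west | 40.0 | 8 | 56 |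
| west | 90.0 | 15 | 28 |

(readings scatter by 2 percentage points)

- at the start none of the gas phase is in solution

- how much target there is at 1.5 h, in percent of the substrate charged
- the change that raises the amount of target at 1.5 h, in percent of the substrate charged most ("none" if none brings more than 2 percentage points) (elm / alder / none)
- amount of target at 1.5 h, in percent of the substrate charged, after alder

- elm: doubling the transfer coefficient of the gas phase, all else as stated
- alder: doubling the saturation concentration of gas phase, all else as stated

We divide the rise of target by the fall of substrate between two readings, so that time drops out. In the west run, from 40.0 min to 90.0 min, target gains 7 percentage points while substrate loses 28 points, which gives 0.250; we call this the late share, the target gained per substrate lost, a selectivity read from the readings.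

Take the charge first. The north-east run, charged 4.12 times lower than the west run, gives 0.270 from 30.0 min to 90.0 min, so on these readings the charge moves the late share little.

Then the time. Target reads 0% in the west run at 15.0 min, with substrate at 82%, and the two runs leave about 30.0% of their substrate at 1.5 h. Our reckoning for the flask is therefore the late share of that difference, 13.0%.

Then elm. If the doubled transfer brought the start of target forward to the west run's 8.00 min, with substrate at 92%, our reckoning for the flask would gain 2.5 points.

Then alder. If [dissolved gas] doubles and the other loss of substrate ignores the gas, the ratio of target to other loss doubles, the late share becomes 0.400, and our reckoning for the flask reaches 20.8% of target. That is a gain of 7.8 points, larger than elm's, so we choose alder.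

The forecast, higher than our 13.0%, gives 15.5% of target, chooses alder and expects 21% after it, noting of the target that “its percentage matches at equal times in both runs”.

The flask gives 17.4% of target. The choice is alder, which adds 11 points against 4.8 points for elm and brings target to 28.0%.

    gas phase ⇌ dissolved gas, rate k1*(csat - [dissolved gas]) (kL = 6.50 × 10⁻⁴ s⁻¹)
    substrate + dissolved gas → target (k = 8.00 × 10⁻⁴ L mol⁻¹ s⁻¹)
    substrate → side product (k = 1.70 × 10⁻⁴ s⁻¹)
    2 substrate → self-condensation product A (k = 3.40 × 10⁻⁷ L mol⁻¹ s⁻¹)
    2 dissolved gas → self-condensation product B (k = 0.00160 L mol⁻¹ s⁻¹)

Between 0.750 h and 1.50 h this flask shows a late share of 0.296. Now read the same flask at 6.0 h. Substrate falls from 28.8% to 0.511%, and the 0.250 read from the west run, taken of that fall and added to the 17.4% of target already there, gives 24.5%. That neighbouring flask holds 26.2% of target, beside 73.2% of side product.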